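**Assumption:** both enantiomers of methyl 3-bromo-2-methylpropanoate (sold, made from the Roche esters) and 4-methoxy-3-methylfuran-2(5H)-one are bought; locants in the text are those of the compound named.

## Retrosynthetic overview

1. Target ⇐ O-demethylation of its 4-O-methyl ether ⇐ Z-selective ylidenation (aldol, then E1cB) of a dienal with bought 4-methoxy-3-methylfuran-2(5H)-one.
2. Dienal ⇐ dienoate ⇐ key union: a visible-light, nickel-catalysed three-component syn-alkenyl-methylation of a terminal alkyne with an E-alkenyl iodide and a methyl radical (makes C7–C8 and C6–CH3 of the dienoate, sets 6E; proposed new method).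
3. Alkenyl iodide ⇐ Takai olefination ⇐ photochemical Giese addition of methyl (2R)-3-bromo-2-methylpropanoate to 3-vinylfuran. Alkyne ⇐ Ohira–Bestmann homologation ⇐ photochemical Giese addition of the (2S)-bromoester to acrolein.
4. Both stereocentres are bought in the two enantiomeric bromoesters and are never a reacting centre.
5. No ring is formed: the furan comes in furan-3-carbaldehyde and the butenolide is bought intact.

## Route

Step 1
Reactants: 1 furan-3-carbaldehyde
Product: 2 3-vinylfuran
Conditions: Ph3PCH3Br, KOtBu, Et2O, 0 °C → rt; distilled, kept as a titrated solution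
Reagents that add atoms: methyltriphenylphosphonium bromide, C[P+](c1ccccc1)(c1ccccc1)c1ccccc1.[Br-]
Why: Wittig methylenation of an aromatic aldehyde with the non-stabilised ylide is fast and clean, and the volatile product is simply carried on in solution.

Step 2
Reactants: 3 methyl (2R)-3-bromo-2-methylpropanoate; 2 3-vinylfuran
Product: 4 methyl (2S)-5-(furan-3-yl)-2-methylpentanoate
Conditions: 2 (2.5 equiv), (TMS)3SiH (1.5 equiv), iPr3SiSH (10 mol%), Ir[dF(CF3)ppy]2(dtbbpy)PF6 (1 mol%), MeCN, 450 nm LEDs, 20 °C
Reagents that add atoms: none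
Why: Photoinitiated silyl-radical bromine abstraction gives a primary radical β to the stereocentre, which adds to the CH2 terminus of 2 (Giese-type anti-Markovnikov hydroalkylation) and is capped by thiol polarity-reversal H-transfer before it can telomerise; C2 is untouched and its descriptor changes only because Br leaves the CIP ranking.

Step 3
Reactants: 4 methyl (2S)-5-(furan-3-yl)-2-methylpentanoate
Product: 5 (2S)-5-(furan-3-yl)-2-methylpentanal
Conditions: iBu2AlH (1.05 equiv), CH2Cl2, −78 °C; MeOH, aq. potassium sodium tartrate; used crude at once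
Reagents that add atoms: none
Why: Partial ester reduction stops at the tetrahedral aluminium hemiacetal at −78 °C for an α-branched methyl ester, and the cold neutral work-up does not epimerise the α-centre.

Step 4
Reactants: 5 (2S)-5-(furan-3-yl)-2-methylpentanal
Product: 6 3-[(4S,5E)-6-iodo-4-methylhex-5-en-1-yl]furan
Conditions: CrCl2 (6 equiv), CHI3 (2 equiv), THF/1,4-dioxane 1:6, 0 °C → rt, dark
Reagents that add atoms: iodoform, IC(I)I
Why: Takai olefination with the geminal dichromium carbenoid gives the E-alkenyl iodide (usually >10:1 for α-branched aldehydes) under non-basic conditions that neither epimerise the α-centre nor touch the furan.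

Step 5
Reactants: 7 methyl (2S)-3-bromo-2-methylpropanoate; 8 acrolein
Product: 9 methyl (2R)-2-methyl-6-oxohexanoate
Conditions: 8 (3 equiv), (TMS)3SiH (1.3 equiv), Ir[dF(CF3)ppy]2(dtbbpy)PF6 (1 mol%), MeCN, 450 nm LEDs, 20 °C
Reagents that add atoms: none
Why: Photoinitiated halogen-atom transfer and Giese addition of the primary radical to acrolein, the α-formyl radical then taking H from Si–H; the stereocentre is β to the radical and is kept.

Step 6
Reactants: 9 methyl (2R)-2-methyl-6-oxohexanoate
Product: 10 methyl (2R)-2-methylhept-6-ynoate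
Conditions: dimethyl (1-diazo-2-oxopropyl)phosphonate (1.3 equiv), K2CO3 (2 equiv), MeOH, 0 °C → rt
Reagents that add atoms: dimethyl (1-diazo-2-oxopropyl)phosphonate (Ohira–Bestmann reagent), COP(=O)(OC)C(=[N+]=[N-])C(C)=O
Why: Seyferth–Gilbert homologation (Ohira–Bestmann variant) turns the unbranched aldehyde into the terminal alkyne; K2CO3/MeOH is too weak to enolise the α-methyl ester and transesterification is degenerate.

Step 7
Reactants: 10 methyl (2R)-2-methylhept-6-ynoate; 6 3-[(4S,5E)-6-iodo-4-methylhex-5-en-1-yl]furan
Product: 11 methyl (2R,6E,8E,10S)-13-(furan-3-yl)-2,6,10-trimethyltrideca-6,8-dienoate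
Conditions: 10 (2.0 equiv), NiBr2(dme) (10 mol%), 4,4'-di-tert-butyl-2,2'-bipyridine (12 mol%), N-acetoxyphthalimide (2.5 equiv, added over 6 h), Hantzsch ester (2.5 equiv), NaHCO3 (3 equiv), DMA, 450 nm LEDs, 25 °C
Reagents that add atoms: N-acetoxyphthalimide, CC(=O)ON1C(=O)c2ccccc2C1=O
Why: Proposed new method: a light-driven nickel-catalysed syn-1,2-alkenyl-methylation of a terminal alkyne, in which zerovalent nickel inserts into the C–I bond of 6, the alkenyl complex of divalent nickel carbometallates 10 in syn fashion with the alkenyl group going to the unhindered terminal carbon (C7–C8 bond), and the resulting dienylnickel captures a methyl radical released (with CO2 and phthalimide anion) by photoexcitation of the electron donor–acceptor complex of N-acetoxyphthalimide and the Hantzsch ester, so that reductive elimination from trivalent nickel puts CH3 on C6 cis to the new C7–C8 bond (6E), keeps 8E and leaves both stereocentres untouched, while the absence of a photosensitiser avoids triplet isomerisation of the diene; the closest known reaction types are the photochemical nickel-catalysed decarboxylative cross-electrophile coupling of N-acyloxyphthalimides with alkenyl or aryl halides and the radical-first, regiochemically opposite, nickel-catalysed three-component alkylarylation of alkynes.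

Step 8
Reactants: 11 methyl (2R,6E,8E,10S)-13-(furan-3-yl)-2,6,10-trimethyltrideca-6,8-dienoate
Product: 12 (2R,6E,8E,10S)-13-(furan-3-yl)-2,6,10-trimethyltrideca-6,8-dienal
Conditions: iBu2AlH (1.05 equiv), CH2Cl2, −78 °C; MeOH, aq. potassium sodium tartrate; used crude at once
Reagents that add atoms: none
Why: Partial reduction of the α-branched methyl ester as in step 3; the hydride does not touch the unactivated diene or the furan, and C2 is not epimerised.

Step 9
Reactants: 13 4-methoxy-3-methylfuran-2(5H)-one; 12 (2R,6E,8E,10S)-13-(furan-3-yl)-2,6,10-trimethyltrideca-6,8-dienal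
Product: 17 (5Z)-5-[(2R,6E,8E,10S)-13-(furan-3-yl)-2,6,10-trimethyltrideca-6,8-dien-1-ylidene]-4-methoxy-3-methylfuran-2(5H)-one, via lithium enolate 14 (not isolated), via lithium aldolate 15 (not isolated), via mesylate 16 (not isolated)
Conditions: 13 (1.2 equiv), LiN(iPr)2 (1.2 equiv), THF, −78 °C; 12, −78 °C, 1 h; MsCl (1.5 equiv), −78 → 0 °C; DBU (3 equiv), 0 °C → rt
Reagents that add atoms: none
Why: C5-lithiation of the methyl tetronate and aldol addition at −78 °C outrun enolisation of the α-branched aldehyde, and in-flask mesylation with DBU-mediated E1cB elimination gives the conjugated ylidene as the Z isomer (chain syn to the ring oxygen, away from the C4 methoxy) without touching the allylic stereocentre.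

Step 10
Reactants: 17 (5Z)-5-[(2R,6E,8E,10S)-13-(furan-3-yl)-2,6,10-trimethyltrideca-6,8-dien-1-ylidene]-4-methoxy-3-methylfuran-2(5H)-one
Product: 18 (5Z)-5-[(2R,6E,8E,10S)-13-(furan-3-yl)-2,6,10-trimethyltrideca-6,8-dien-1-ylidene]-4-hydroxy-3-methylfuran-2(5H)-one (CNP0223721.1)
Conditions: LiCl (10 equiv), DMF, 90 °C, argon; then cold 0.5 M HCl
Reagents that add atoms: none
Why: Krapcho-type SN2 demethylation, in which chloride attacks the O-methyl of the vinylogous carbonate and releases the stabilised tetronate anion under neutral conditions that leave the Z-ylidene, diene, furan and both stereocentres alone; acidification gives the tetronic acid.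

## Compound list

1 | furan-3-carbaldehyde | O=Cc1ccoc1 | starting material
2 | 3-vinylfuran | C=Cc1ccoc1 | intermediate
3 | methyl (2R)-3-bromo-2-methylpropanoate | COC(=O)[C@@H](C)CBr | starting material
4 | methyl (2S)-5-(furan-3-yl)-2-methylpentanoate | COC(=O)[C@@H](C)CCCc1ccoc1 | intermediate
5 | (2S)-5-(furan-3-yl)-2-methylpentanal | O=C[C@@H](C)CCCc1ccoc1 | intermediate
6 | 3-[(4S,5E)-6-iodo-4-methylhex-5-en-1-yl]furan | I/C=C/[C@@H](C)CCCc1ccoc1 | intermediate
7 | methyl (2S)-3-bromo-2-methylpropanoate | COC(=O)[C@H](C)CBr | starting material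
8 | acrolein (prop-2-enal) | C=CC=O | starting material
9 | methyl (2R)-2-methyl-6-oxohexanoate | COC(=O)[C@H](C)CCCC=O | intermediate
10 | methyl (2R)-2-methylhept-6-ynoate | COC(=O)[C@H](C)CCCC#C | intermediate
11 | methyl (2R,6E,8E,10S)-13-(furan-3-yl)-2,6,10-trimethyltrideca-6,8-dienoate | COC(=O)[C@H](C)CCC/C(C)=C/C=C/[C@@H](C)CCCc1ccoc1 | intermediate
12 | (2R,6E,8E,10S)-13-(furan-3-yl)-2,6,10-trimethyltrideca-6,8-dienal | O=C[C@H](C)CCC/C(C)=C/C=C/[C@@H](C)CCCc1ccoc1 | intermediate
13 | 4-methoxy-3-methylfuran-2(5H)-one | COC1=C(C)C(=O)OC1 | starting material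
14 | lithium 4-methoxy-3-methylfuran-2-olate (C5-lithiated 13) | [Li+].COc1coc([O-])c1C | intermediate (not isolated)
15 | lithium alkoxide of 5-[(2R,6E,8E,10S)-13-(furan-3-yl)-1-hydroxy-2,6,10-trimethyltrideca-6,8-dien-1-yl]-4-methoxy-3-methylfuran-2(5H)-one (mixture at the two new centres) | [Li+].[O-]C([C@H](C)CCC/C(C)=C/C=C/[C@@H](C)CCCc1ccoc1)C1OC(=O)C(C)=C1OC | intermediate (not isolated)
16 | methanesulfonate of the aldol adduct in 15 (mixture at the two new centres) | CS(=O)(=O)OC([C@H](C)CCC/C(C)=C/C=C/[C@@H](C)CCCc1ccoc1)C1OC(=O)C(C)=C1OC | intermediate (not isolated)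
17 | (5Z)-5-[(2R,6E,8E,10S)-13-(furan-3-yl)-2,6,10-trimethyltrideca-6,8-dien-1-ylidene]-4-methoxy-3-methylfuran-2(5H)-one | CC1=C(OC)/C(=C/[C@H](C)CCC/C(C)=C/C=C/[C@@H](C)CCCc2ccoc2)OC1=O | intermediate
18 | (5Z)-5-[(2R,6E,8E,10S)-13-(furan-3-yl)-2,6,10-trimethyltrideca-6,8-dien-1-ylidene]-4-hydroxy-3-methylfuran-2(5H)-one | CC1=C(O)/C(=C/[C@H](C)CCC/C(C)=C/C=C/[C@@H](C)CCCc2ccoc2)OC1=O | target

## Step count and risks

Total steps: 10. Longest linear sequence: 8 (1 → 2 → 4 → 5 → 6 → 11 → 12 → 17 → 18).

**Step 7 (proposed new method).** Three things can go wrong: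
- the alkenylnickel may take the methyl radical before the alkyne inserts, giving the propenyl compound;
- the methyl radical may add to the alkyne first, giving the regioisomer;
- the dienylnickel may be protonated, giving the unmethylated diene.

Slow ester addition, excess 10 and the bicarbonate buffer are the levers against these. The fallback sets out from 10 (with 6) and comes back at 11 by the known Negishi sequence. Zirconium-catalysed carboalumination of 10 (Me3Al 3 equiv, Cp2ZrCl2 20 mol%, CH2Cl2, 0 °C; the ester only complexes Me3Al) gives [(1E,6R)-7-methoxy-2,6-dimethyl-7-oxohept-1-en-1-yl]dimethylalane F1, which is not isolated. Adding ZnCl2 in THF, Pd(PPh3)4 (5 mol%) and 6 at rt gives 11 with the same 6E,8E geometry.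

**Step 2 (radical hydroalkylation of 3-vinylfuran).** Telomerisation of 2, hydrosilylation and loss of the volatile alkene are the risks. The fallback sets out from 3 and comes back at 4, and makes step 1 unnecessary. The same photochemical silane-mediated Giese addition is run on vinylboronic acid pinacol ester to give methyl (2S)-2-methyl-5-(4,4,5,5-tetramethyl-1,3,2-dioxaborolan-2-yl)pentanoate F2. A B-alkyl Suzuki–Miyaura coupling of F2 with 3-bromofuran (Pd(OAc)2, RuPhos, K3PO4, toluene/H2O, 80 °C) then gives 4.

**Step 9 (one-pot aldol, mesylation, elimination).** The risks are base-induced epimerisation of 12, incomplete in-flask mesylation and an E/Z mixture. The fallback sets out from 13 (with 12) and comes back at 17 by a non-basic vinylogous Mukaiyama aldol. Treating 13 with TBSOTf and Et3N (CH2Cl2, 0 °C) gives tert-butyl[(4-methoxy-3-methylfuran-2-yl)oxy]dimethylsilane F3. F3 and 12 with BF3·OEt2 (CH2Cl2, −78 °C) give the isolated aldol 5-[(2R,6E,8E,10S)-13-(furan-3-yl)-1-hydroxy-2,6,10-trimethyltrideca-6,8-dien-1-yl]-4-methoxy-3-methylfuran-2(5H)-one F4. MsCl/Et3N then DBU converts F4 through mesylate 16 into 17.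

## Further compounds

F1 | step 7 | [(1E,6R)-7-methoxy-2,6-dimethyl-7-oxohept-1-en-1-yl]dimethylalane | COC(=O)[C@H](C)CCC/C(C)=C/[Al](C)C
F2 | step 2 | methyl (2S)-2-methyl-5-(4,4,5,5-tetramethyl-1,3,2-dioxaborolan-2-yl)pentanoate | COC(=O)[C@@H](C)CCCB1OC(C)(C)C(C)(C)O1
F3 | step 9 | tert-butyl[(4-methoxy-3-methylfuran-2-yl)oxy]dimethylsilane | COc1coc(O[Si](C)(C)C(C)(C)C)c1C
F4 | step 9 | 5-[(2R,6E,8E,10S)-13-(furan-3-yl)-1-hydroxy-2,6,10-trimethyltrideca-6,8-dien-1-yl]-4-methoxy-3-methylfuran-2(5H)-one | OC([C@H](C)CCC/C(C)=C/C=C/[C@@H](C)CCCc1ccoc1)C1OC(=O)C(C)=C1OC
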